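**Retrosynthetic overview**
1. Ambrein is disconnected at the C11–C12 bond (Biellmann-type sulfone alkylation, then reductive desulfonylation) into an 8α-hydroxydrimanyl sulfone (**4**) and a γ-monocyclofarnesyl-type allylic bromide (**10**).
2. **4** comes from a chiral-acid (IDPi) proton-initiated bicyclization of farnesyl phenyl sulfone (**3**). Ring A closes first, then ring B, and water captures the C8 cation. This sets C5, C10, C9 and C8.
3. **10** comes from ethyl ester **8**, which is made by IDPi monocyclization of ethyl farnesoate (**7**). The conjugated enoate cannot close a second ring, so only ring A forms, and this sets C5′.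
4. All rings are formed before coupling, and no stereocenter is touched afterwards. The starting materials are achiral, commercial farnesyl bromide and geranylacetone.

Assumptions: (E,E)-farnesyl bromide and (E)-geranylacetone are commercially available. The same IDPi enantiomer, found by screening, gives the natural series in both cyclizations.

## Route

**Step 1**
Reactants: **1** (2E,6E)-farnesyl bromide; **2** sodium benzenesulfinate
Product: **3** (2E,6E)-farnesyl phenyl sulfone
Conditions: 2 (1.2 equiv), DMF, 25 °C, 3 h
Reagents that add atoms: sodium benzenesulfinate, O=S([O-])c1ccccc1.[Na+]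
Why: SN2 displacement of the allylic bromide by sulfinate. The alkene geometry is retained and no stereocenter is formed.

**Step 2**
Reactants: **3**; water
Product: **4** 8α-hydroxy-11-(phenylsulfonyl)drimane (trans-decalin; 5α-H, 9α-H, 10β-CH3, 8α-OH/8β-CH3, 4,4-dimethyl, CH2SO2Ph on C9)
Conditions: chiral IDPi (5 mol %), H2O (5 equiv), pentane/CH2Cl2 9:1, –40 °C, 72 h
Reagents that add atoms: water, O
Why: Proposed new method: the IDPi protonates the terminal alkene inside a chiral confined ion pair. The E,E-substrate folds chair–chair, closing ring A (C4–C5) and then ring B (C10–C9) to give the C8 tertiary cation. Water captures it from the α face, because the β face is shielded by the axial C10 methyl, and the proton returns to the catalyst. This sets C5, C10, C9 and C8. The closest known reactions are IDPi-catalysed homofarnesol→ambrox cyclization (intramolecular oxygen capture) and the hydroxylative termination of class II terpene cyclases.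

**Step 3**
Reactants: **5** (E)-geranylacetone; **6** triethyl phosphonoacetate
Product: **7** ethyl (2E,6E)-farnesoate
Conditions: NaH (1.3 equiv), THF, 0 °C → 25 °C, 16 h; chromatographic removal of the minor 2Z isomer
Reagents that add atoms: triethyl phosphonoacetate, CCOC(=O)CP(=O)(OCC)OCC
Why: Horner–Wadsworth–Emmons olefination, which is E-selective for the new trisubstituted enoate.

**Step 4**
Reactants: **7**
Product: **8** ethyl (E)-3-methyl-5-[(S)-6,6-dimethyl-2-methylenecyclohexyl]pent-2-enoate
Conditions: chiral IDPi (5 mol %), cyclohexane, 4 Å MS, –30 °C, 4 d
Reagents that add atoms: none (isomerization)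
Why: Proposed new method: the IDPi protonates C10 of the terminal alkene. Chair-like closure of C11 onto C6 forms the C5′ stereocenter and a tertiary C7 cation. The conjugated, electron-poor enoate is too weakly nucleophilic to close a second ring. The basic IDPi anion then removes a proton from the C7 methyl, giving the exocyclic methylene kinetically; the low temperature and finite conversion limit re-protonation and isomerization to the endocyclic β-isomer. The closest known reactions are proton-initiated IDPi/Lewis-acid-assisted Brønsted acid polyene cyclizations and the exo-methylene termination of achilleol-type cyclases.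

**Step 5**
Reactants: **8**
Product: **9** (2E)-3-methyl-5-[(S)-6,6-dimethyl-2-methylenecyclohexyl]pent-2-en-1-ol
Conditions: DIBAL-H (2.5 equiv), CH2Cl2, –78 → 0 °C, 1 h
Reagents that add atoms: none (hydride only)
Why: 1,2-Reduction of the ester to the allylic alcohol. Both isolated alkenes and C5′ are untouched.

**Step 6**
Reactants: **9**
Product: **10** (2E)-1-bromo-3-methyl-5-[(S)-6,6-dimethyl-2-methylenecyclohexyl]pent-2-ene
Conditions: PPh3 (1.3 equiv), CBr4 (1.3 equiv), CH2Cl2, 0 °C, 1 h
Reagents that add atoms: carbon tetrabromide, BrC(Br)(Br)Br
Why: Appel bromination by SN2 at a primary allylic carbon, which is mild enough to leave the exocyclic alkene intact.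

**Step 7**
Reactants: **4**; **10**
Product: **11** C11-phenylsulfonyl ambrein, a mixture of C11 epimers (C11 is removed in step 8)
Conditions: **4**, n-BuLi (2.2 equiv), THF, –78 → –20 °C; then DMPU (10 equiv), **10** (1.3 equiv), –78 → 0 °C
Reagents that add atoms: none
Why: Alkylation of the α-sulfonyl carbanion (the first equivalent of base forms the tertiary alkoxide) by SN2 at the allylic CH2Br. This is the standard Biellmann-type tail-to-tail coupling, and the E-alkene and all existing stereocenters are retained.

**Step 8**
Reactants: **11**
Product: **12** ambrein
Conditions: Li (10 equiv), EtNH2/THF, –78 → –20 °C, 30 min; solid NH4Cl quench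
Reagents that add atoms: none (H only)
Why: Reductive desulfonylation by single-electron transfer and protonation (Julia/Biellmann type). The isolated alkenes and the tertiary alcohol survive, and the C11 epimers converge to the CH2 of the target.

## Compound list
1 | (2E,6E)-farnesyl bromide | CC(C)=CCC/C(C)=C/CC/C(C)=C/CBr | starting material
2 | sodium benzenesulfinate | [Na+].[O-]S(=O)c1ccccc1 | starting material
3 | (2E,6E)-farnesyl phenyl sulfone | CC(C)=CCC/C(C)=C/CC/C(C)=C/CS(=O)(=O)c1ccccc1 | intermediate
4 | 8α-hydroxy-11-(phenylsulfonyl)drimane | O=S(=O)(c1ccccc1)C[C@@H]1[C@@]2(C)CCCC(C)(C)[C@@H]2CC[C@@]1(C)O | intermediate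
5 | (E)-geranylacetone | CC(C)=CCC/C(C)=C/CCC(C)=O | starting material
6 | triethyl phosphonoacetate | CCOC(=O)CP(=O)(OCC)OCC | starting material
7 | ethyl (2E,6E)-farnesoate | CC(C)=CCC/C(C)=C/CC/C(C)=C/C(=O)OCC | intermediate
8 | ethyl (E)-3-methyl-5-[(S)-6,6-dimethyl-2-methylenecyclohexyl]pent-2-enoate | C=C1CCCC(C)(C)[C@@H]1CC/C(C)=C/C(=O)OCC | intermediate
9 | (2E)-3-methyl-5-[(S)-6,6-dimethyl-2-methylenecyclohexyl]pent-2-en-1-ol | C=C1CCCC(C)(C)[C@@H]1CC/C(C)=C/CO | intermediate
10 | (2E)-1-bromo-3-methyl-5-[(S)-6,6-dimethyl-2-methylenecyclohexyl]pent-2-ene | C=C1CCCC(C)(C)[C@@H]1CC/C(C)=C/CBr | intermediate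
11 | C11-phenylsulfonyl ambrein (C11 epimer mixture) | C=C1CCCC(C)(C)[C@@H]1CC/C(C)=C/CC(S(=O)(=O)c1ccccc1)[C@@H]1[C@@]2(C)CCCC(C)(C)[C@@H]2CC[C@@]1(C)O | intermediate
12 | ambrein | C=C1CCCC(C)(C)[C@@H]1CC/C(C)=C/CC[C@@H]1[C@@]2(C)CCCC(C)(C)[C@@H]2CC[C@@]1(C)O | target

## Totals
Total steps: 8. Longest linear sequence: 6 (geranylacetone → 7 → 8 → 9 → 10 → 11 → ambrein).

## Three steps most likely to fail
1. **Step 4 (proposed new: γ-selective, enantioselective monocyclization).** Risks are isomerization to the β/α-olefins and low ee.
   Fallback (known chemistry, different mechanism): a terminal-selective Shi asymmetric epoxidation (L-fructose-derived ketone, Oxone) of 7, then Cp2TiCl-catalysed radical epoxypolyene monocyclization (exocyclic-alkene-selective), then Barton–McCombie removal of the C3 hydroxyl, to give 8.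
2. **Step 2 (proposed new: hydroxylative bicyclization).** Risks are elimination instead of water capture, monocyclic by-products, and the deactivated allylic sulfone alkene.
   Fallback: a known chiral Lewis-acid-assisted Brønsted acid cyclization of 3 with deprotonative termination to the drim-8(12)-ene sulfone, then α-face epoxidation (mCPBA) and hydride opening at the CH2 (LiEt3BH) to give 4.
3. **Step 7 (hindered dianion alkylation).** Risks are low conversion and O-alkylation.
   Fallback: a different bond polarity. Run the step-2 cyclization on farnesyl acetate, using acetate participation to fix the C8 oxygen, then deacetylate, do a selective Appel bromination at C11, protect the tertiary alcohol as its TES ether, form the Grignard reagent, couple it with **10** under Li2CuCl4 catalysis, and remove the TES group with TBAF.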